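**Plan**

- Retrosynthesis: ring C is opened at C3–C4, the acyloin bond between the ring A aryl ketone carbon (C4) and the carbinol carbon (C3), giving a dialdehyde. The O1–C2 aryl ether is then cut to a ring A salicylaldehyde and a 1-arylallyl alcohol (vinyl = masked C3 aldehyde). The dihydrofuran C3a–C3 bond is cut last, to an aryl C–H and a β-aryloxycinnamate made from a phenol and an arylpropiolate.
- Forward order: the dihydrofuran ring is closed first by imine-directed C–H alkylation, ring A is attached as an aryl ether, and ring C is closed last by a carbene-catalysed crossed benzoin.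
- Stereochemistry: benzofuran C2 comes from a chiral imine auxiliary and benzofuran C3 from base equilibration to trans. Flavanonol C3 comes from the chiral carbene, and C2 from dynamic kinetic resolution in the same step.
- Enabling feature: in the open form C4 is an aldehyde carbon on ring A and C3 an aldehyde whose neighbour C2–H is benzylic, α-aryloxy and α-formyl, hence readily epimerized. In ring C the C4 ketone is conjugated to ring A, so the 3-hydroxy-4-ketone is the stable ketol.

Key step: step 11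

Assumption: the enantiomer of each of the two chiral controllers (the 1-aminoindane imine auxiliary in step 4 and the aminoindanol-derived triazolium carbene in step 11) is chosen to deliver the drawn product; both antipodes of each are commercial.

**Route**

Step 1
Reactants: 1 4-(benzyloxy)-3-methoxybenzaldehyde
Product: 2 1-(benzyloxy)-4-(2,2-dibromoethenyl)-2-methoxybenzene
Conditions: CBr4, PPh3, CH2Cl2, 0 °C
Reagents that add atoms: carbon tetrabromide, BrC(Br)(Br)Br
Why: Ramirez dibromo-olefination (first half of the Corey–Fuchs sequence) converts the aromatic aldehyde into the 1,1-dibromoalkene under neutral conditions that leave the benzyl and methyl ethers untouched.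

Step 2
Reactants: 2 1-(benzyloxy)-4-(2,2-dibromoethenyl)-2-methoxybenzene
Product: 4 methyl 3-[4-(benzyloxy)-3-methoxyphenyl]prop-2-ynoate, via lithium acetylide 3 (not isolated)
Conditions: n-BuLi (2.1 equiv), THF, −78 °C; then ClCO2Me, −78 °C to rt
Reagents that add atoms: methyl chloroformate, COC(=O)Cl
Why: Second half of the Corey–Fuchs reaction, in which bromine–lithium exchange and elimination give the lithium acetylide, which is acylated in the same flask by the chloroformate.

Step 3
Reactants: 4 methyl 3-[4-(benzyloxy)-3-methoxyphenyl]prop-2-ynoate; 5 4-(benzyloxy)-3-hydroxybenzaldehyde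
Product: 6 methyl (2Z)-3-[2-(benzyloxy)-5-formylphenoxy]-3-[4-(benzyloxy)-3-methoxyphenyl]prop-2-enoate
Conditions: K2CO3 (0.5 equiv), DMF, 50 °C
Reagents that add atoms: none
Why: Oxa-Michael addition of the phenoxide to the ynoate, where anti addition should favour the Z isomer (aryloxy cis to the ester); any E isomer is removed by crystallization or chromatography because step 4 needs one alkene geometry.

Step 4
Reactants: 6 methyl (2Z)-3-[2-(benzyloxy)-5-formylphenoxy]-3-[4-(benzyloxy)-3-methoxyphenyl]prop-2-enoate; 7 1-aminoindane of the required handedness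
Product: 10 methyl (2R,3S)-7-(benzyloxy)-2-[4-(benzyloxy)-3-methoxyphenyl]-4-formyl-2,3-dihydro-1-benzofuran-3-carboxylate, via N-indanyl imine 8 (not isolated), via cyclized imine 9 (not isolated)
Conditions: 7 (1.05 equiv), 4 Å MS, toluene, rt; then [RhCl(coe)2]2 (5 mol %), FcPCy2 [(dicyclohexylphosphino)ferrocene, Fe(C5H5)(C5H4PCy2)] (15 mol %), 75 °C; then 1 M HCl (aq), THF, rt
Reagents that add atoms: water, O
Why: Imine-directed C–H activation and intramolecular alkene hydroarylation with monovalent rhodium, in which oxidative addition of the ortho C–H bond between the imine and the aryloxy group, hydride insertion into the tethered enol ether and C–C reductive elimination add aryl and hydrogen syn across the Z alkene to give the 2,3-cis dihydrobenzofuran, the chiral N-indanyl group selecting the alkene face and so setting C2 as R, after which mild acid returns the aldehyde and releases the auxiliary.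

Step 5
Reactants: 10 methyl (2R,3S)-7-(benzyloxy)-2-[4-(benzyloxy)-3-methoxyphenyl]-4-formyl-2,3-dihydro-1-benzofuran-3-carboxylate
Product: 11 methyl (2R,3R)-7-(benzyloxy)-2-[4-(benzyloxy)-3-methoxyphenyl]-4-formyl-2,3-dihydro-1-benzofuran-3-carboxylate
Conditions: NaOMe (0.2 equiv), MeOH–THF, rt
Reagents that add atoms: none
Why: Base epimerization through the ester enolate at C3 should convert the cis ester into the thermodynamically favoured 2,3-trans isomer, so C3 is relayed from C2 (which has no acidic hydrogen), and recrystallization at this stage is foreseen to upgrade enantiomeric purity if required.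

Step 6
Reactants: 11 methyl (2R,3R)-7-(benzyloxy)-2-[4-(benzyloxy)-3-methoxyphenyl]-4-formyl-2,3-dihydro-1-benzofuran-3-carboxylate
Product: 13 1-[(2R,3S)-7-(benzyloxy)-2-[4-(benzyloxy)-3-methoxyphenyl]-3-(hydroxymethyl)-2,3-dihydro-1-benzofuran-4-yl]prop-2-en-1-ol (both carbinol epimers), via bromomagnesium alkoxide 12 (not isolated)
Conditions: CH2=CHMgBr (1.2 equiv), THF, −78 °C; then LiAlH4, −78 to 0 °C; Rochelle salt (aq)
Reagents that add atoms: vinylmagnesium bromide, C=C[Mg]Br
Why: Chemoselective Grignard 1,2-addition to the aldehyde beside the methyl ester at low temperature, followed in the same flask by LiAlH4 reduction of the ester (or of the δ-lactone if the alkoxide has closed onto it) to the primary alcohol; the new carbinol centre forms as a mixture, which is harmless because this centre is re-equilibrated in step 11.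

Step 7
Reactants: 13 1-[(2R,3S)-7-(benzyloxy)-2-[4-(benzyloxy)-3-methoxyphenyl]-3-(hydroxymethyl)-2,3-dihydro-1-benzofuran-4-yl]prop-2-en-1-ol
Product: 14 1-[(2R,3S)-7-(benzyloxy)-2-[4-(benzyloxy)-3-methoxyphenyl]-3-({[tert-butyl(dimethyl)silyl]oxy}methyl)-2,3-dihydro-1-benzofuran-4-yl]prop-2-en-1-ol (both carbinol epimers)
Conditions: TBSCl (1.05 equiv), imidazole, CH2Cl2, 0 °C
Reagents that add atoms: tert-butyldimethylsilyl chloride, CC(C)(C)[Si](C)(C)Cl
Why: Silylation should be selective for the unhindered primary alcohol over the hindered secondary benzylic-allylic alcohol, which stays free for step 9.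

Step 8
Reactants: 15 2,4,6-trihydroxybenzaldehyde
Product: 16 2,4-bis(benzyloxy)-6-hydroxybenzaldehyde
Conditions: BnBr (2.05 equiv), K2CO3, DMF, 0 °C to rt
Reagents that add atoms: benzyl bromide, BrCc1ccccc1
Why: Williamson etherification in which the hydroxyl that is hydrogen-bonded to the formyl group is the least nucleophilic and should remain free.

Step 9
Reactants: 14 1-[(2R,3S)-7-(benzyloxy)-2-[4-(benzyloxy)-3-methoxyphenyl]-3-({[tert-butyl(dimethyl)silyl]oxy}methyl)-2,3-dihydro-1-benzofuran-4-yl]prop-2-en-1-ol; 16 2,4-bis(benzyloxy)-6-hydroxybenzaldehyde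
Product: 17 2,4-bis(benzyloxy)-6-({1-[(2R,3S)-7-(benzyloxy)-2-[4-(benzyloxy)-3-methoxyphenyl]-3-({[tert-butyl(dimethyl)silyl]oxy}methyl)-2,3-dihydro-1-benzofuran-4-yl]prop-2-en-1-yl}oxy)benzaldehyde (both ether epimers)
Conditions: PPh3, DIAD, toluene, 0 °C to rt
Reagents that add atoms: none
Why: Mitsunobu etherification, in which the acidic salicylaldehyde-type phenol displaces the oxyphosphonium group at the carbinol carbon to give the branched allyl aryl ether; the configuration of this carbon is not controlled and need not be.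

Step 10
Reactants: 17 2,4-bis(benzyloxy)-6-({1-[(2R,3S)-7-(benzyloxy)-2-[4-(benzyloxy)-3-methoxyphenyl]-3-({[tert-butyl(dimethyl)silyl]oxy}methyl)-2,3-dihydro-1-benzofuran-4-yl]prop-2-en-1-yl}oxy)benzaldehyde
Product: 18 2,4-bis(benzyloxy)-6-{1-[(2R,3S)-7-(benzyloxy)-2-[4-(benzyloxy)-3-methoxyphenyl]-3-({[tert-butyl(dimethyl)silyl]oxy}methyl)-2,3-dihydro-1-benzofuran-4-yl]-2-oxoethoxy}benzaldehyde (both epimers at the ether carbon)
Conditions: OsO4 (2 mol %), NaIO4 (4 equiv), 2,6-lutidine, 1,4-dioxane–H2O (3:1), rt; taken on without chromatography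
Reagents that add atoms: sodium periodate, [Na+].[O-]I(=O)(=O)=O (oxygen relayed by the catalytic OsO4)
Why: Lemieux–Johnson oxidation, in which catalytic dihydroxylation of the only alkene and periodate cleavage unmask the second aldehyde under nearly neutral conditions that should spare the electron-rich arenes, the silyl ether and the benzyl ethers.

Step 11
Reactants: 18 2,4-bis(benzyloxy)-6-{1-[(2R,3S)-7-(benzyloxy)-2-[4-(benzyloxy)-3-methoxyphenyl]-3-({[tert-butyl(dimethyl)silyl]oxy}methyl)-2,3-dihydro-1-benzofuran-4-yl]-2-oxoethoxy}benzaldehyde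
Product: 19 (2R,3R)-5,7-bis(benzyloxy)-2-[(2R,3S)-7-(benzyloxy)-2-[4-(benzyloxy)-3-methoxyphenyl]-3-({[tert-butyl(dimethyl)silyl]oxy}methyl)-2,3-dihydro-1-benzofuran-4-yl]-3-hydroxy-2,3-dihydro-4H-chromen-4-one
Conditions: cis-2-(pentafluorophenyl)-5a,10b-dihydro-4H,6H-indeno[2,1-b][1,2,4]triazolo[4,3-d][1,4]oxazin-2-ium tetrafluoroborate (15 mol %, the enantiomer that gives the (2R,3R) ketol), i-Pr2NEt (1 equiv), toluene, rt, argon
Reagents that add atoms: none
Why: Proposed new method: the triazolylidene carbene adds to the ring A aldehyde of 18 to give an enaminol (Breslow intermediate) whose nucleophilic carbon, the future C4, attacks the α-aryloxy aldehyde carbon, the future C3, and after proton transfer the carbene is expelled, so the C3–C4 bond, the C4 ketone and the C3 hydroxyl arise together. The closest known reaction type is the carbene-catalysed enantioselective intramolecular crossed benzoin cyclization of 2-(2-oxoalkoxy)benzaldehydes to 3-hydroxychroman-4-ones, extended here to an aldehyde acceptor that carries an epimerizable α-stereocentre. Ring C closes in a 6-exo-trig mode, the acyl anion equivalent adding to the C=O bond. C3 is set by the catalyst, whose aminoindanol backbone shields one face of the enaminol and thereby selects the aldehyde face; C2 is set by dynamic kinetic resolution, because the C2–H of 18 is benzylic, α-aryloxy and α to the aldehyde and should be exchanged by the amine faster than cyclization, while only the epimer that can place the benzofuranyl group pseudo-equatorial on the catalyst-selected face closes readily, which leads to the diequatorial 2,3-trans ketol. The step needs the ring A aldehyde and not the aliphatic one to become the acyl anion, which the substrate should secure because the α,α-disubstituted aliphatic aldehyde is the more hindered donor and the far better acceptor, and because benzoin formation is reversible and the ring-A-conjugated aryl ketone is the thermodynamic ketol. It also needs benzoin closure to outrun the reversible 5-exo aldol of the C2 enol onto the ring A aldehyde, which the weak amine base favours, and the two remote dihydrobenzofuran stereocentres are untouched, so the outcome should be governed by the catalyst.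

Step 12
Reactants: 19 (2R,3R)-5,7-bis(benzyloxy)-2-[(2R,3S)-7-(benzyloxy)-2-[4-(benzyloxy)-3-methoxyphenyl]-3-({[tert-butyl(dimethyl)silyl]oxy}methyl)-2,3-dihydro-1-benzofuran-4-yl]-3-hydroxy-2,3-dihydro-4H-chromen-4-one
Product: 20 (2R,3R)-5,7-bis(benzyloxy)-2-[(2R,3S)-7-(benzyloxy)-2-[4-(benzyloxy)-3-methoxyphenyl]-3-(hydroxymethyl)-2,3-dihydro-1-benzofuran-4-yl]-3-hydroxy-2,3-dihydro-4H-chromen-4-one
Conditions: HF·pyridine, THF–pyridine, 0 °C to rt
Reagents that add atoms: none
Why: Fluoride cleavage of the primary silyl ether under buffered, weakly acidic conditions that should not epimerize the base-sensitive dihydroflavonol.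

Step 13
Reactants: 20 (2R,3R)-5,7-bis(benzyloxy)-2-[(2R,3S)-7-(benzyloxy)-2-[4-(benzyloxy)-3-methoxyphenyl]-3-(hydroxymethyl)-2,3-dihydro-1-benzofuran-4-yl]-3-hydroxy-2,3-dihydro-4H-chromen-4-one
Product: 21 (2R,3R)-3,5,7-trihydroxy-2-[(2R,3S)-7-hydroxy-2-(4-hydroxy-3-methoxyphenyl)-3-(hydroxymethyl)-2,3-dihydro-1-benzofuran-4-yl]-2,3-dihydro-4H-chromen-4-one
Conditions: H2 (1 atm), 10% Pd/C, EtOAc–MeOH, rt
Reagents that add atoms: none
Why: Hydrogenolysis of the four aryl benzyl ethers under neutral conditions, in which the cyclic benzylic ethers at C2 of the chromanone and of the dihydrobenzofuran and the aryl ketone are expected to survive if the reaction is stopped once the benzyl ethers are consumed.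

**Compound list**

1 | 4-(benzyloxy)-3-methoxybenzaldehyde | COc1cc(C=O)ccc1OCc1ccccc1 | starting material
2 | 1-(benzyloxy)-4-(2,2-dibromoethenyl)-2-methoxybenzene | COc1cc(C=C(Br)Br)ccc1OCc1ccccc1 | intermediate
3 | lithium [4-(benzyloxy)-3-methoxyphenyl]acetylide | COc1cc(C#C[Li])ccc1OCc1ccccc1 | intermediate (not isolated)
4 | methyl 3-[4-(benzyloxy)-3-methoxyphenyl]prop-2-ynoate | COC(=O)C#Cc1ccc(OCc2ccccc2)c(OC)c1 | intermediate
5 | 4-(benzyloxy)-3-hydroxybenzaldehyde | O=Cc1ccc(OCc2ccccc2)c(O)c1 | starting material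
6 | methyl (2Z)-3-[2-(benzyloxy)-5-formylphenoxy]-3-[4-(benzyloxy)-3-methoxyphenyl]prop-2-enoate | COC(=O)/C=C(\Oc1cc(C=O)ccc1OCc1ccccc1)c1ccc(OCc2ccccc2)c(OC)c1 | intermediate
7 | 1-aminoindane, 2,3-dihydro-1H-inden-1-amine (one enantiomer; configuration of the auxiliary not encoded in the SMILES of 7–9) | NC1CCc2ccccc21 | starting material
8 | (E)-N-(indan-1-yl) imine of 6 | COC(=O)/C=C(\Oc1cc(/C=N/C2CCc3ccccc32)ccc1OCc1ccccc1)c1ccc(OCc2ccccc2)c(OC)c1 | intermediate (not isolated)
9 | (E)-N-(indan-1-yl) imine of 10 (cyclized imine, 2,3-cis) | COc1cc([C@@H]2Oc3c(OCc4ccccc4)ccc(/C=N/C4CCc5ccccc54)c3[C@@H]2C(=O)OC)ccc1OCc1ccccc1 | intermediate (not isolated)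
10 | methyl (2R,3S)-7-(benzyloxy)-2-[4-(benzyloxy)-3-methoxyphenyl]-4-formyl-2,3-dihydro-1-benzofuran-3-carboxylate (cis) | COc1cc([C@@H]2Oc3c(OCc4ccccc4)ccc(C=O)c3[C@@H]2C(=O)OC)ccc1OCc1ccccc1 | intermediate
11 | methyl (2R,3R)-7-(benzyloxy)-2-[4-(benzyloxy)-3-methoxyphenyl]-4-formyl-2,3-dihydro-1-benzofuran-3-carboxylate (trans) | COc1cc([C@@H]2Oc3c(OCc4ccccc4)ccc(C=O)c3[C@H]2C(=O)OC)ccc1OCc1ccccc1 | intermediate
12 | bromomagnesium alkoxide of methyl (2R,3R)-7-(benzyloxy)-2-[4-(benzyloxy)-3-methoxyphenyl]-4-(1-hydroxyprop-2-en-1-yl)-2,3-dihydro-1-benzofuran-3-carboxylate (both carbinol epimers) | COc1cc([C@@H]2Oc3c(OCc4ccccc4)ccc(C(O[Mg]Br)C=C)c3[C@H]2C(=O)OC)ccc1OCc1ccccc1 | intermediate (not isolated)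
13 | 1-[(2R,3S)-7-(benzyloxy)-2-[4-(benzyloxy)-3-methoxyphenyl]-3-(hydroxymethyl)-2,3-dihydro-1-benzofuran-4-yl]prop-2-en-1-ol (both carbinol epimers) | COc1cc([C@@H]2Oc3c(OCc4ccccc4)ccc(C(O)C=C)c3[C@H]2CO)ccc1OCc1ccccc1 | intermediate
14 | 1-[(2R,3S)-7-(benzyloxy)-2-[4-(benzyloxy)-3-methoxyphenyl]-3-({[tert-butyl(dimethyl)silyl]oxy}methyl)-2,3-dihydro-1-benzofuran-4-yl]prop-2-en-1-ol (both carbinol epimers) | COc1cc([C@@H]2Oc3c(OCc4ccccc4)ccc(C(O)C=C)c3[C@H]2CO[Si](C)(C)C(C)(C)C)ccc1OCc1ccccc1 | intermediate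
15 | 2,4,6-trihydroxybenzaldehyde | O=Cc1c(O)cc(O)cc1O | starting material
16 | 2,4-bis(benzyloxy)-6-hydroxybenzaldehyde | O=Cc1c(O)cc(OCc2ccccc2)cc1OCc1ccccc1 | intermediate
17 | 2,4-bis(benzyloxy)-6-({1-[(2R,3S)-7-(benzyloxy)-2-[4-(benzyloxy)-3-methoxyphenyl]-3-({[tert-butyl(dimethyl)silyl]oxy}methyl)-2,3-dihydro-1-benzofuran-4-yl]prop-2-en-1-yl}oxy)benzaldehyde (both ether epimers) | COc1cc([C@@H]2Oc3c(OCc4ccccc4)ccc(C(C=C)Oc4cc(OCc5ccccc5)cc(OCc5ccccc5)c4C=O)c3[C@H]2CO[Si](C)(C)C(C)(C)C)ccc1OCc1ccccc1 | intermediate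
18 | 2,4-bis(benzyloxy)-6-{1-[(2R,3S)-7-(benzyloxy)-2-[4-(benzyloxy)-3-methoxyphenyl]-3-({[tert-butyl(dimethyl)silyl]oxy}methyl)-2,3-dihydro-1-benzofuran-4-yl]-2-oxoethoxy}benzaldehyde (both epimers at the ether carbon) | COc1cc([C@@H]2Oc3c(OCc4ccccc4)ccc(C(C=O)Oc4cc(OCc5ccccc5)cc(OCc5ccccc5)c4C=O)c3[C@H]2CO[Si](C)(C)C(C)(C)C)ccc1OCc1ccccc1 | intermediate
19 | (2R,3R)-5,7-bis(benzyloxy)-2-[(2R,3S)-7-(benzyloxy)-2-[4-(benzyloxy)-3-methoxyphenyl]-3-({[tert-butyl(dimethyl)silyl]oxy}methyl)-2,3-dihydro-1-benzofuran-4-yl]-3-hydroxy-2,3-dihydro-4H-chromen-4-one | COc1cc([C@@H]2Oc3c(OCc4ccccc4)ccc([C@H]4Oc5cc(OCc6ccccc6)cc(OCc6ccccc6)c5C(=O)[C@@H]4O)c3[C@H]2CO[Si](C)(C)C(C)(C)C)ccc1OCc1ccccc1 | intermediate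
20 | (2R,3R)-5,7-bis(benzyloxy)-2-[(2R,3S)-7-(benzyloxy)-2-[4-(benzyloxy)-3-methoxyphenyl]-3-(hydroxymethyl)-2,3-dihydro-1-benzofuran-4-yl]-3-hydroxy-2,3-dihydro-4H-chromen-4-one | COc1cc([C@@H]2Oc3c(OCc4ccccc4)ccc([C@H]4Oc5cc(OCc6ccccc6)cc(OCc6ccccc6)c5C(=O)[C@@H]4O)c3[C@H]2CO)ccc1OCc1ccccc1 | intermediate
21 | (2R,3R)-3,5,7-trihydroxy-2-[(2R,3S)-7-hydroxy-2-(4-hydroxy-3-methoxyphenyl)-3-(hydroxymethyl)-2,3-dihydro-1-benzofuran-4-yl]-2,3-dihydro-4H-chromen-4-one | COc1cc([C@@H]2Oc3c(O)ccc([C@H]4Oc5cc(O)cc(O)c5C(=O)[C@@H]4O)c3[C@H]2CO)ccc1O | target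

**Step count and risks**

Total step count: 13. Longest linear sequence: 12 steps (steps 1–7 and 9–13, from compound 1); step 8 is a one-step side branch.

Steps most likely to fail:

1. Step 11 (carbene-catalysed crossed benzoin with dynamic kinetic resolution). Possible failures are acyl anion formation at the aliphatic instead of the ring A aldehyde, aldol closure of the C2 enol onto the ring A aldehyde, cyclization of the mismatched C2 epimer before it has equilibrated, or a catalyst sense that conflicts with the resident stereocentres. The fallback uses the established chalcone epoxide construction of dihydroflavonols, which closes ring C at O1–C2 instead. It sets out from 14: exhaustive Lemieux–Johnson cleavage (OsO4 cat., excess NaIO4) of the 1-arylallyl alcohol gives (2R,3S)-7-(benzyloxy)-2-[4-(benzyloxy)-3-methoxyphenyl]-3-({[tert-butyl(dimethyl)silyl]oxy}methyl)-2,3-dihydro-1-benzofuran-4-carbaldehyde F1. Commercial 1-[2,4-bis(benzyloxy)-6-hydroxyphenyl]ethan-1-one F2 is protected with MOMCl and i-Pr2NEt to give 1-[2,4-bis(benzyloxy)-6-(methoxymethoxy)phenyl]ethan-1-one F3. Claisen–Schmidt condensation of F1 with F3 (KOH, EtOH–THF) gives the (E)-chalcone F4, and Julia–Colonna epoxidation (poly-L-leucine, urea–H2O2, DBU, THF) gives the (2R,3S)-epoxy ketone F5. HCl in MeOH–THF then removes the methoxymethyl and silyl groups and lets the freed phenol open the epoxide at the benzylic carbon, the former α-carbon becoming C3 (R) and C2 settling trans to it, so the route is rejoined at 20.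

2. Step 9 (Mitsunobu etherification). The doubly activated, electron-rich oxyphosphonium intermediate may ionize, leading to attack at the alkene terminus (linear cinnamyl ether) or to C-alkylation of the phloroglucinol-type ring. The fallback replaces the SN2 displacement by a metal-catalysed allylic substitution. From 14, ClCO2Me and pyridine give the allylic methyl carbonate F6. Branched-selective allylic etherification with the sodium phenoxide of 16, using [Ir(cod)Cl]2 (monovalent iridium) and a BINOL-derived phosphoramidite ligand in THF, then gives 17, where the route is rejoined.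

3. Step 4 (auxiliary-controlled C–H alkylation). Face selectivity in the hydride insertion may be poor, or be eroded by non-uniform alkene geometry in 6, and enrichment by crystallization may not succeed. The fallback gives up asymmetric induction in favour of resolution. From 6, condensation with benzylamine gives the achiral N-benzyl imine F7. The same rhodium-catalysed cyclization gives the racemic cis cyclized N-benzyl imine F8. Acid hydrolysis gives the racemic cis aldehyde ester F9, and NaOMe in MeOH gives the racemic trans aldehyde ester F10. Preparative chromatography of F10 on a chiral stationary phase then delivers the (2R,3R) enantiomer, which is 11, where the route is rejoined.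

Further compounds
F1 | step 11 | (2R,3S)-7-(benzyloxy)-2-[4-(benzyloxy)-3-methoxyphenyl]-3-({[tert-butyl(dimethyl)silyl]oxy}methyl)-2,3-dihydro-1-benzofuran-4-carbaldehyde | COc1cc([C@@H]2Oc3c(OCc4ccccc4)ccc(C=O)c3[C@H]2CO[Si](C)(C)C(C)(C)C)ccc1OCc1ccccc1
F2 | step 11 | 1-[2,4-bis(benzyloxy)-6-hydroxyphenyl]ethan-1-one | CC(=O)c1c(O)cc(OCc2ccccc2)cc1OCc1ccccc1
F3 | step 11 | 1-[2,4-bis(benzyloxy)-6-(methoxymethoxy)phenyl]ethan-1-one | CC(=O)c1c(OCOC)cc(OCc2ccccc2)cc1OCc1ccccc1
F4 | step 11 | (2E)-3-[(2R,3S)-7-(benzyloxy)-2-[4-(benzyloxy)-3-methoxyphenyl]-3-({[tert-butyl(dimethyl)silyl]oxy}methyl)-2,3-dihydro-1-benzofuran-4-yl]-1-[2,4-bis(benzyloxy)-6-(methoxymethoxy)phenyl]prop-2-en-1-one | COc1cc([C@@H]2Oc3c(OCc4ccccc4)ccc(/C=C/C(=O)c4c(OCOC)cc(OCc5ccccc5)cc4OCc4ccccc4)c3[C@H]2CO[Si](C)(C)C(C)(C)C)ccc1OCc1ccccc1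
F5 | step 11 | [(2R,3S)-3-[(2R,3S)-7-(benzyloxy)-2-[4-(benzyloxy)-3-methoxyphenyl]-3-({[tert-butyl(dimethyl)silyl]oxy}methyl)-2,3-dihydro-1-benzofuran-4-yl]oxiran-2-yl][2,4-bis(benzyloxy)-6-(methoxymethoxy)phenyl]methanone | COc1cc([C@@H]2Oc3c(OCc4ccccc4)ccc([C@@H]4O[C@H]4C(=O)c4c(OCOC)cc(OCc5ccccc5)cc4OCc4ccccc4)c3[C@H]2CO[Si](C)(C)C(C)(C)C)ccc1OCc1ccccc1
F6 | step 9 | 1-[(2R,3S)-7-(benzyloxy)-2-[4-(benzyloxy)-3-methoxyphenyl]-3-({[tert-butyl(dimethyl)silyl]oxy}methyl)-2,3-dihydro-1-benzofuran-4-yl]prop-2-en-1-yl methyl carbonate (both epimers) | COc1cc([C@@H]2Oc3c(OCc4ccccc4)ccc(C(OC(=O)OC)C=C)c3[C@H]2CO[Si](C)(C)C(C)(C)C)ccc1OCc1ccccc1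
F7 | step 4 | (E)-N-benzyl imine of 6 | COC(=O)/C=C(\Oc1cc(/C=N/Cc2ccccc2)ccc1OCc1ccccc1)c1ccc(OCc2ccccc2)c(OC)c1
F8 | step 4 | racemic cis cyclized (E)-N-benzyl imine, methyl (2R*,3S*)-7-(benzyloxy)-2-[4-(benzyloxy)-3-methoxyphenyl]-4-[(benzylimino)methyl]-2,3-dihydro-1-benzofuran-3-carboxylate (one enantiomer drawn) | COc1cc([C@@H]2Oc3c(OCc4ccccc4)ccc(/C=N/Cc4ccccc4)c3[C@@H]2C(=O)OC)ccc1OCc1ccccc1
F9 | step 4 | racemic methyl (2R*,3S*)-7-(benzyloxy)-2-[4-(benzyloxy)-3-methoxyphenyl]-4-formyl-2,3-dihydro-1-benzofuran-3-carboxylate (cis, one enantiomer drawn) | COc1cc([C@@H]2Oc3c(OCc4ccccc4)ccc(C=O)c3[C@@H]2C(=O)OC)ccc1OCc1ccccc1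
F10 | step 4 | racemic methyl (2R*,3R*)-7-(benzyloxy)-2-[4-(benzyloxy)-3-methoxyphenyl]-4-formyl-2,3-dihydro-1-benzofuran-3-carboxylate (trans, one enantiomer drawn) | COc1cc([C@@H]2Oc3c(OCc4ccccc4)ccc(C=O)c3[C@H]2C(=O)OC)ccc1OCc1ccccc1
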